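## Retrosynthetic overview

1. The last step removes four aryl acetates under neutral conditions. Before it, the key step puts in the benzofuranone C4–OH and the flavonol C5–OH together: each sits peri to a ring carbonyl (benzofuranone C3=O, pyranone C4=O), and each carbonyl oxygen can reach exactly one C–H through a five-membered metallacycle.
2. The 4,5-dideoxy spiro hemiketal comes from an open 2-aroyl-2-aryl-benzofuran-3(2H)-one. When the flavonol O7 is freed, it adds to the aroyl ketone and closes the dihydrofuran ring (O7–C(OH)Ar–C2(spiro)–C8), the only ring formed in the route.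
3. The quaternary C2 is set by a catalytic enantioselective O→C aroyl shift of a 3-aroyloxy-2-arylbenzofuran.
4. The C2–C8 bond is made by Negishi coupling of a benzofuran-2-ylzinc reagent with an 8-iodoflavone; the flavonol and benzofuranone ring systems are bought.
5. The iodide comes from 3,7,4'-trihydroxyflavone (acetylation, 7-deacetylation, C8 iodination, benzyl exchange); the zinc reagent comes from 6-hydroxybenzofuran-3(2H)-one.

Key step: step 13

Assumption: the hemiketal carbon equilibrates by ring–chain tautomerism and settles in the configuration of the target (OH syn to the benzofuranone C3=O, aryl syn to O1), so only the spiro carbon has to be set.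

Locants for the spiro compounds: benzofuranone atoms are unprimed; furo[2,3-h]chromenone atoms are primed (5' = flavonol C5, 8' = hemiketal carbon, 9' = spiro carbon = benzofuranone C2).

## Route

Step 1
Reactants: 1 3,7,4'-trihydroxyflavone
Product: 2 3,7,4'-triacetoxyflavone
Conditions: Ac2O, pyridine, DMAP (cat.), rt
Reagents that add atoms: acetic anhydride, CC(=O)OC(C)=O
Why: Exhaustive O-acetylation under nucleophilic catalysis converts all three hydroxyls to acetates, so that the next step can single out O7 and the B ring is deactivated for the later iodination.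

Step 2
Reactants: 2 3,7,4'-triacetoxyflavone
Product: 3 3,4'-diacetoxy-7-hydroxyflavone
Conditions: PhSH, imidazole, NMP, 0 °C → rt
Reagents that add atoms: none
Why: Imidazole-catalysed thiolysis should cleave only the 7-acetate, whose phenoxide is the best leaving group (para-conjugated to C4=O), a selectivity established for flavone peracetates.

Step 3
Reactants: 3 3,4'-diacetoxy-7-hydroxyflavone
Product: 4 3,4'-diacetoxy-7-hydroxy-8-iodoflavone
Conditions: NIS, TsOH (cat.), MeCN, 0 °C → rt, dark
Reagents that add atoms: N-iodosuccinimide, O=C1CCC(=O)N1I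
Why: Electrophilic aromatic iodination should go to C8, the position ortho to the free 7-OH that 7-hydroxychromones prefer, while the acetates keep the B ring unreactive and one equivalent of NIS limits 6,8-di-iodination.

Step 4
Reactants: 4 3,4'-diacetoxy-7-hydroxy-8-iodoflavone
Product: 6 3,7,4'-tris(benzyloxy)-8-iodoflavone, via 3,7,4'-trihydroxy-8-iodoflavone 5 (not isolated)
Conditions: K2CO3, MeOH/THF, rt, Ar; evaporate; BnBr, K2CO3, DMF, 60 °C
Reagents that add atoms: benzyl bromide, BrCc1ccccc1
Why: Base methanolysis of the two acetates followed by Williamson benzylation of all three phenoxides should give a coupling partner with no base- or nucleophile-labile group, and argon prevents base-mediated oxygenation of the free flavonol.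

Step 5
Reactants: 7 6-hydroxybenzofuran-3(2H)-one
Product: 8 6-(benzyloxy)benzofuran-3(2H)-one
Conditions: BnBr (1.05 equiv), K2CO3 (1.1 equiv), DMF, rt
Reagents that add atoms: benzyl bromide, BrCc1ccccc1
Why: Williamson etherification with one equivalent of mild base should alkylate the acidic para-acyl phenol in preference to C2 of the ketone.

Step 6
Reactants: 8 6-(benzyloxy)benzofuran-3(2H)-one
Product: 10 6-(benzyloxy)-3-(methoxymethoxy)benzofuran, via potassium enolate 9 (not isolated)
Conditions: KHMDS, THF, −78 °C; MOMCl, −78 → 0 °C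
Reagents that add atoms: chloromethyl methyl ether, COCCl
Why: The potassium enolate is an aromatic benzofuran-3-olate and the hard, oxocarbenium-like electrophile MOMCl should alkylate it on oxygen, giving an enol ether that also directs the next lithiation.

Step 7
Reactants: 10 6-(benzyloxy)-3-(methoxymethoxy)benzofuran; 6 3,7,4'-tris(benzyloxy)-8-iodoflavone
Product: 13 3,7,4'-tris(benzyloxy)-8-[6-(benzyloxy)-3-(methoxymethoxy)benzofuran-2-yl]flavone, via 2-lithiobenzofuran 11 (not isolated), via benzofuran-2-ylzinc chloride 12 (not isolated)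
Conditions: n-BuLi, THF, −78 °C; ZnCl2, −78 °C → rt; 6, Pd2(dba)3, SPhos, THF, 60 °C
Reagents that add atoms: none
Why: Lithiation at C2 (the most acidic C–H, between O1 and the chelating 3-OMOM), transmetalation to zinc and Negishi coupling with a bulky biarylphosphine should form the hindered C2–C8 bond without touching the chromone carbonyl.

Step 8
Reactants: 13 3,7,4'-tris(benzyloxy)-8-[6-(benzyloxy)-3-(methoxymethoxy)benzofuran-2-yl]flavone
Product: 14 6-(benzyloxy)-2-[3,7,4'-tris(benzyloxy)flavon-8-yl]benzofuran-3(2H)-one (racemic, C2–H labile)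
Conditions: 2 M aq. HCl, THF, 40 °C, Ar (degassed)
Reagents that add atoms: none
Why: Acetal hydrolysis of the enol MOM ether releases the enol, which tautomerises to the ketone; the benzyl ethers are stable, and the air-sensitive 2-aryl ketone is taken on at once under argon.

Step 9
Reactants: 14 6-(benzyloxy)-2-[3,7,4'-tris(benzyloxy)flavon-8-yl]benzofuran-3(2H)-one; 15 4-(benzyloxy)benzoyl chloride
Product: 16 6-(benzyloxy)-2-[3,7,4'-tris(benzyloxy)flavon-8-yl]benzofuran-3-yl 4-(benzyloxy)benzoate
Conditions: Et3N, CH2Cl2, 0 °C, Ar (no DMAP)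
Reagents that add atoms: none
Why: Amine-mediated acylation of the readily formed enolate should occur on oxygen, because C2 is shielded by the di-ortho-substituted aryl group, and leaving out any nucleophilic catalyst prevents a racemic O→C shift.

Step 10
Reactants: 16 6-(benzyloxy)-2-[3,7,4'-tris(benzyloxy)flavon-8-yl]benzofuran-3-yl 4-(benzyloxy)benzoate
Product: 17 (R)-6-(benzyloxy)-2-[4-(benzyloxy)benzoyl]-2-[3,7,4'-tris(benzyloxy)flavon-8-yl]benzofuran-3(2H)-one
Conditions: planar-chiral ferrocene-fused 4-pyrrolidinopyridine (C5Ph5 type, 5–10 mol%), t-AmOH or CH2Cl2, rt to 35 °C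
Reagents that add atoms: none
Why: Proposed new method: an enantioselective Steglich/Black-type O→C aroyl shift in which the chiral pyridine opens the enol ester to an N-aroylpyridinium/benzofuran-3-olate ion pair and C2 of the enolate attacks the acyl group inside that chiral pair, so the quaternary C2 (R) is set by catalyst-controlled facial selection; the shift is downhill because an aromatic enol ester becomes a non-enolisable 1,3-diketone, the closest known reaction is the rearrangement of O-acylated benzofuran-2(3H)-ones, oxindoles and azlactones with planar-chiral PPY or TADMAP catalysts, and the hand of the catalyst that gives (R) has to be found by screening.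

Step 11
Reactants: 17 (R)-6-(benzyloxy)-2-[4-(benzyloxy)benzoyl]-2-[3,7,4'-tris(benzyloxy)flavon-8-yl]benzofuran-3(2H)-one
Product: 19 (2S,8'R)-3',6,8'-trihydroxy-2',8'-bis(4-hydroxyphenyl)spiro[benzofuran-2(3H),9'(8'H)-furo[2,3-h]chromene]-3,4'-dione, via open-chain pentaphenol 18 (not isolated)
Conditions: H2 (1 atm), Pd(OH)2/C, THF/EtOAc, rt
Reagents that add atoms: none
Why: Neutral hydrogenolysis removes the five benzyl ethers and the freed 7-OH adds to the neighbouring aroyl ketone (5-exo-trig hemiketalisation); the spiro carbon is untouched (its descriptor changes from R to S only through CIP priorities) and the hemiketal carbon (R) is set under thermodynamic control with OH syn to C3=O.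

Step 12
Reactants: 19 the 4,5'-dideoxy spiro hemiketal tetraphenol
Product: 20 (2S,8'R)-3',6-diacetoxy-2',8'-bis(4-acetoxyphenyl)-8'-hydroxyspiro[benzofuran-2(3H),9'(8'H)-furo[2,3-h]chromene]-3,4'-dione
Conditions: Ac2O (4.4 equiv), pyridine, CH2Cl2, 0 °C, Ar
Reagents that add atoms: acetic anhydride, CC(=O)OC(C)=O
Why: Chemoselective acetylation should take the four unhindered phenolic and enolic hydroxyls, because the tertiary hemiketal OH is inert and the ring-opened 7-phenol is both scarce and flanked by two ortho substituents.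

Step 13
Reactants: 20 the dideoxy tetra-acetate
Product: 22 (2S,8'R)-3',6-diacetoxy-2',8'-bis(4-acetoxyphenyl)-4,5',8'-trihydroxyspiro[benzofuran-2(3H),9'(8'H)-furo[2,3-h]chromene]-3,4'-dione, via bis(trifluoroacetate) 21 (not isolated)
Conditions: [RuCl2(p-cymene)]2 (10 mol%), PhI(OCOCF3)2 (4 equiv), TFA/TFAA, 80 °C; then H2O/THF, rt
Reagents that add atoms: [bis(trifluoroacetoxy)iodo]benzene, O=C(OI(OC(=O)C(F)(F)F)c1ccccc1)C(F)(F)F
Why: Proposed new method: each ring ketone binds Ru(II) through oxygen and delivers it by carboxylate-assisted metalation–deprotonation to the single C–H it can reach (benzofuranone C3=O to C4–H, pyranone C4=O to C5'–H, each through a five-membered ruthenacycle), the iodine(III) reagent oxidises the aryl–Ru species, and C–O reductive elimination gives the aryl trifluoroacetates 21, which TFAA keeps masked against over-oxidation until aqueous work-up. The closest known reactions are the Ru(II)/iodine(III) ortho-hydroxylation of aryl ketones and the C5-hydroxylation of flavones and chromones in TFA/TFAA; new here are the five-ring benzofuranone carbonyl as director, the twofold use in one molecule and the spiro hemiketal as bystander. No ring is closed and no stereocentre is formed: the spiro carbon is quaternary with no enolisation path in acid, and the hemiketal carbon, if it ionises in TFA, should return to the same thermodynamic diastereomer on hydration. The step needs site selectivity for the two directed C–H bonds over all other aryl C–H bonds; this is secured because each carbonyl has exactly one ortho or peri C–H (the other flank is C7a–O or C3'–OAc), the acetates keep the phenol rings inert to the oxidant, and the closed hemiketal hides the third ketone, which could otherwise direct ruthenium into a 4-acetoxyphenyl ring. Any acetate exchanged for trifluoroacetate is lost on work-up and converges in step 14.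

Step 14
Reactants: 22 the 4,5'-dihydroxy tetra-acetate
Product: 23 (2S,8'R)-3',4,5',6,8'-pentahydroxy-2',8'-bis(4-hydroxyphenyl)spiro[benzofuran-2(3H),9'(8'H)-furo[2,3-h]chromene]-3,4'-dione (target)
Conditions: NH4OAc, MeOH/H2O (4:1), rt, Ar (degassed)
Reagents that add atoms: none
Why: Acetate-buffered methanolysis at neutral pH should cleave the four aryl acetates without the alkoxide or hydroxide that could open the hemiketal and start a retro-Claisen cleavage at the spiro carbon, and the hydrogen-bonded 4- and 5'-hydroxyls are left alone.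

## Compound list

1 | 3,7,4'-trihydroxyflavone | O=c1c(O)c(-c2ccc(O)cc2)oc2cc(O)ccc12 | starting material
2 | 3,7,4'-triacetoxyflavone | O=c1c(OC(C)=O)c(-c2ccc(OC(C)=O)cc2)oc2cc(OC(C)=O)ccc12 | intermediate
3 | 3,4'-diacetoxy-7-hydroxyflavone | O=c1c(OC(C)=O)c(-c2ccc(OC(C)=O)cc2)oc2cc(O)ccc12 | intermediate
4 | 3,4'-diacetoxy-7-hydroxy-8-iodoflavone | O=c1c(OC(C)=O)c(-c2ccc(OC(C)=O)cc2)oc2c(I)c(O)ccc12 | intermediate
5 | 3,7,4'-trihydroxy-8-iodoflavone (not isolated) | O=c1c(O)c(-c2ccc(O)cc2)oc2c(I)c(O)ccc12 | intermediate
6 | 3,7,4'-tris(benzyloxy)-8-iodoflavone | O=c1c(OCc2ccccc2)c(-c2ccc(OCc3ccccc3)cc2)oc2c(I)c(OCc3ccccc3)ccc12 | intermediate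
7 | 6-hydroxybenzofuran-3(2H)-one | O=C1COc2cc(O)ccc12 | starting material
8 | 6-(benzyloxy)benzofuran-3(2H)-one | O=C1COc2cc(OCc3ccccc3)ccc12 | intermediate
9 | potassium 6-(benzyloxy)benzofuran-3-olate (not isolated) | [K+].[O-]c1coc2cc(OCc3ccccc3)ccc12 | intermediate
10 | 6-(benzyloxy)-3-(methoxymethoxy)benzofuran | COCOc1coc2cc(OCc3ccccc3)ccc12 | intermediate
11 | 6-(benzyloxy)-2-lithio-3-(methoxymethoxy)benzofuran (not isolated) | COCOc1c([Li])oc2cc(OCc3ccccc3)ccc12 | intermediate
12 | [6-(benzyloxy)-3-(methoxymethoxy)benzofuran-2-yl]zinc chloride (not isolated) | COCOc1c([Zn]Cl)oc2cc(OCc3ccccc3)ccc12 | intermediate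
13 | 3,7,4'-tris(benzyloxy)-8-[6-(benzyloxy)-3-(methoxymethoxy)benzofuran-2-yl]flavone | COCOc1c(-c2c(OCc3ccccc3)ccc3c(=O)c(OCc4ccccc4)c(-c4ccc(OCc5ccccc5)cc4)oc23)oc2cc(OCc3ccccc3)ccc12 | intermediate
14 | 6-(benzyloxy)-2-[3,7,4'-tris(benzyloxy)flavon-8-yl]benzofuran-3(2H)-one (racemic, C2–H labile) | O=C1c2ccc(OCc3ccccc3)cc2OC1c1c(OCc2ccccc2)ccc2c(=O)c(OCc3ccccc3)c(-c3ccc(OCc4ccccc4)cc3)oc12 | intermediate
15 | 4-(benzyloxy)benzoyl chloride | O=C(Cl)c1ccc(OCc2ccccc2)cc1 | starting material
16 | 6-(benzyloxy)-2-[3,7,4'-tris(benzyloxy)flavon-8-yl]benzofuran-3-yl 4-(benzyloxy)benzoate | O=C(Oc1c(-c2c(OCc3ccccc3)ccc3c(=O)c(OCc4ccccc4)c(-c4ccc(OCc5ccccc5)cc4)oc23)oc2cc(OCc3ccccc3)ccc12)c1ccc(OCc2ccccc2)cc1 | intermediate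
17 | (R)-6-(benzyloxy)-2-[4-(benzyloxy)benzoyl]-2-[3,7,4'-tris(benzyloxy)flavon-8-yl]benzofuran-3(2H)-one | O=C1c2ccc(OCc3ccccc3)cc2O[C@@]1(C(=O)c1ccc(OCc2ccccc2)cc1)c1c(OCc2ccccc2)ccc2c(=O)c(OCc3ccccc3)c(-c3ccc(OCc4ccccc4)cc3)oc12 | intermediate
18 | (R)-6-hydroxy-2-(4-hydroxybenzoyl)-2-(3,7,4'-trihydroxyflavon-8-yl)benzofuran-3(2H)-one (open-chain form, not isolated) | O=C1c2ccc(O)cc2O[C@@]1(C(=O)c1ccc(O)cc1)c1c(O)ccc2c(=O)c(O)c(-c3ccc(O)cc3)oc12 | intermediate
19 | (2S,8'R)-3',6,8'-trihydroxy-2',8'-bis(4-hydroxyphenyl)spiro[benzofuran-2(3H),9'(8'H)-furo[2,3-h]chromene]-3,4'-dione (4,5'-dideoxy target) | O=C1c2ccc(O)cc2O[C@@]12c1c(ccc3c(=O)c(O)c(-c4ccc(O)cc4)oc13)O[C@]2(O)c1ccc(O)cc1 | intermediate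
20 | (2S,8'R)-dideoxy tetra-acetate (3',6-diacetoxy, both aryl groups 4-acetoxyphenyl, 8'-OH free) | O=C1c2ccc(OC(C)=O)cc2O[C@@]12c1c(ccc3c(=O)c(OC(C)=O)c(-c4ccc(OC(C)=O)cc4)oc13)O[C@]2(O)c1ccc(OC(C)=O)cc1 | intermediate
21 | (2S,8'R)-4,5'-bis(trifluoroacetoxy) tetra-acetate (not isolated) | O=C1c2c(OC(=O)C(F)(F)F)cc(OC(C)=O)cc2O[C@@]12c1c(cc(OC(=O)C(F)(F)F)c3c(=O)c(OC(C)=O)c(-c4ccc(OC(C)=O)cc4)oc13)O[C@]2(O)c1ccc(OC(C)=O)cc1 | intermediate
22 | (2S,8'R)-4,5'-dihydroxy tetra-acetate | O=C1c2c(O)cc(OC(C)=O)cc2O[C@@]12c1c(cc(O)c3c(=O)c(OC(C)=O)c(-c4ccc(OC(C)=O)cc4)oc13)O[C@]2(O)c1ccc(OC(C)=O)cc1 | intermediate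
23 | (2S,8'R)-3',4,5',6,8'-pentahydroxy-2',8'-bis(4-hydroxyphenyl)spiro[benzofuran-2(3H),9'(8'H)-furo[2,3-h]chromene]-3,4'-dione (CNP0283000.1) | O=C1c2c(O)cc(O)cc2O[C@@]12c1c(cc(O)c3c(=O)c(O)c(-c4ccc(O)cc4)oc13)O[C@]2(O)c1ccc(O)cc1 | target

## Step count and risks

Total step count: 14. Longest linear sequence: 12 (steps 1–4, then 7–14).

Steps most likely to fail:

1. Step 13 (Proposed new method). The second hydroxylation may stall at the benzofuranone, because a five-ring ketone gives a wide, strained bite for cyclometalation. The hot acidic oxidant may also degrade the ionised hemiketal. Fallback: setting out from 20, the C–O bonds are made in two stages by known reactions. Iridium-catalysed ketone-directed ortho C–H borylation ([Ir(OMe)(cod)]2, AsPh3, B2pin2, octane, 120 °C, the conditions used for aryl ketones) would give the 4,5'-bis(pinacolboronate) F1. Oxone in aqueous acetone then oxidises both C–B bonds under acidic conditions that spare the acetates, and the route is rejoined at 22.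

2. Step 10 (Proposed new method). The chiral ion pair may give poor facial selection at the crowded C2, or may collapse back to the enol ester and leave the shift sluggish. Fallback: setting out from 16, achiral DMAP (10 mol%, CH2Cl2, rt) carries out the ordinary Steglich-type O→C acyl shift to the racemic diketone F2. Preparative chromatography on a chiral stationary phase (SFC) separates the enantiomers, and the (R)-enantiomer rejoins the route at 17.

3. Step 12. Pyridine may promote ring opening of the hemiketal and acetylation of the liberated 7-phenol, or the flavonol 3-OH may lag behind, so that chemoselectivity is lost. Fallback: setting out from 19, Ac2O with catalytic Sc(OTf)3 in MeCN at 0 °C acetylates all five hydroxyls under acidic conditions, in which no phenoxide of the ring-opened form exists. This gives the closed penta-acetate F3 with the hemiketal capped as its ketal acetate. Brief solvolysis of that one acid-labile ester (aq. TFA/THF, rt) frees the hemiketal again, and the route is rejoined at 20.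

## Further compounds

F1 | step 13 | (2S,8'R)-dideoxy tetra-acetate 4,5'-bis(pinacolboronate) | O=C1c2c(B3OC(C)(C)C(C)(C)O3)cc(OC(C)=O)cc2O[C@@]12c1c(cc(B3OC(C)(C)C(C)(C)O3)c3c(=O)c(OC(C)=O)c(-c4ccc(OC(C)=O)cc4)oc13)O[C@]2(O)c1ccc(OC(C)=O)cc1
F2 | step 10 | racemic 6-(benzyloxy)-2-[4-(benzyloxy)benzoyl]-2-[3,7,4'-tris(benzyloxy)flavon-8-yl]benzofuran-3(2H)-one | O=C1c2ccc(OCc3ccccc3)cc2OC1(C(=O)c1ccc(OCc2ccccc2)cc1)c1c(OCc2ccccc2)ccc2c(=O)c(OCc3ccccc3)c(-c3ccc(OCc4ccccc4)cc3)oc12
F3 | step 12 | (2S)-dideoxy penta-acetate with 8'-acetoxy ketal (either configuration at C8') | O=C1c2ccc(OC(C)=O)cc2O[C@@]12c1c(ccc3c(=O)c(OC(C)=O)c(-c4ccc(OC(C)=O)cc4)oc13)OC2(OC(C)=O)c1ccc(OC(C)=O)cc1
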